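The substrate has two takers in this scheme, partner and target, and the four set-ups differ in when target first stands beside it.

    substrate + partner → intermediate A (k1 = 0.233 L mol⁻¹ s⁻¹)
    second reagent + intermediate A → intermediate B (k2 = 0.103 L mol⁻¹ s⁻¹)
    third reagent + intermediate B → target (k3 = 1.19 L mol⁻¹ s⁻¹)
    substrate + target → side product A (k4 = 0.416 L mol⁻¹ s⁻¹)
    intermediate B → side product B (k5 = 0.00167 s⁻¹)

in all of them: substrate 20 mM; partner 1.10 equiv

| charge | second reagent | third reagent | time | remark |
|---|---|---|---|---|
| epsilon | 1.10 equiv | 1.05 equiv | 50 min | a closed flask charged with all of it at once and left for 50 min |
| beta | 1.10 equiv (fed, over 40.0 min) | 1.05 equiv | 50 min | a stirred flask in which second reagent is dosed at a steady rate over 40.0 min without added volume, worked up at 50 min |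
| alpha | 1.10 equiv | 1.05 equiv (fed, over 40.0 min) | 50 min | all but third reagent at the start; third reagent goes in evenly over 40.0 min, the run ends at 50 min |
| eta | 1.10 equiv | 1.05 equiv |  | one stirred flow tank at steady state, fed with the mixture as stated, mean residence time 50 min |

- in percentages every species weighs as the substrate in it: one side product A counts as two
- the stated concentrations are those of everything mixed, before any reaction; amounts are the same in each set-up
- the feed brings no volume worth counting
- run time (epsilon): 50 min

* the set-up with the highest share of target in all that became target or side product A or side product B, at the outlet or at the end ("none" if the first two lie within 2 percentage points) (epsilon / beta / alpha / eta / none)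
* share of target in all that became target or side product A or side product B, at the outlet or at the end, epsilon
* share of target in all that became target or side product A or side product B, at the outlet or at the end, beta
* share of target in all that became target or side product A or side product B, at the outlet or at the end, alpha
* share of target in all that became target or side product A or side product B, at the outlet or at the end, eta

I divided the constant of target's loss to side product A by that of substrate's reaction with partner and called the quotient the survival exponent, a selectivity factor: 1.79. Both rates are first order in substrate. So in a closed flask with partner charged at the start, dividing one by the other removes substrate and time, and the integral closes: a target molecule survives to the end with a chance equal to the partner fraction at the end over the partner fraction at its birth, raised to that exponent.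

The first setting is the partner charge. With 1.10 equiv, partner can fall to 9.09 % of its charge, and a target born at the first moment then keeps 1.38 %. I therefore wanted late births and more partner.

The second is dosing the second reagent, as in beta. Substrate's half-life by partner alone, as charged, is 2.3 min, shorter than the 40.0 min feed, so I expected later births and beta above epsilon.

The third is dosing the third reagent, as in alpha. This also delays births, but intermediate B leaks to side product B with a half-life of 6.9 min, and its reaction with third reagent matches that leak at a third reagent level of 0.0702 of the substrate charge. The survival exponent gave me no order of alpha against epsilon.

The last is the vessel. In eta, births have no order, and target at charged substrate has a half-life of 1.4 min, shorter than the 50 min stay, so I expected a poor share there.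

The forecast gave 49.3 % for epsilon, 65.5 % for beta, 44 % for alpha and 17.1 % for eta, and chose beta; its ground for that flask was “Slow dosing of the second reagent”, which lets substrate be consumed before much target exists.

The simulation gave 49.4 %, 64.9 %, 42.4 % and 17.0 % in that order, with beta ahead, though beta still held 15.3 % as intermediate A at 50.0 min. Beta ended with 19.3 % of its partner, so a target born at its first moment kept 5.32 %. The neighbour with 4.40 equiv of partner ended with 77.3 %, so such a target kept 63.1 %, and its share was 89.9 %. The neighbour with 0.660 equiv ended with 2.44 %, so such a target kept 0.133 %; its share was 21.2 %, with 65.7 % of the substrate in side product A.

The constants are made up; the flask was simulated.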